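## Retrosynthetic overview
1. The 3'-OH is removed first. It goes in last by lithiation/borylation/oxidation of the only C–H flanked by two methoxy groups (between 2'-OMe and 4'-OMe).
2. Ring C is opened at O1–C2. It is closed by an enantioselective, anti-Markovnikov 6-endo hydroetherification of a 2-(2-arylallyl)phenol, which forms the C–O bond and sets C3 as (S) in one step.
3. The 1,1-disubstituted alkene comes from Suzuki–Miyaura coupling of a ring A 2-bromoallyl arene with 2,4,5-trimethoxyphenylboronic acid (ring B).
4. The 2-bromoallyl arene comes from the aromatic Claisen rearrangement of the mono(2-bromoallyl) ether of 2-methoxyresorcinol.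
5. Rings A and B are bought. Ring C is the only ring formed (step 4).

Assumption: the sense of induction of the new thiol catalyst cannot be predicted, so whichever antipode gives (3S) in a test run is used. The catalyst is made separately from BINOL and is not counted in the steps.

## Route

Step 1
Reactants: 1 2-methoxybenzene-1,3-diol (2-methoxyresorcinol); 2 2,3-dibromoprop-1-ene
Product: 3 3-[(2-bromoprop-2-en-1-yl)oxy]-2-methoxyphenol
Conditions: 1 (1.5 equiv), 2 (1.0 equiv), K2CO3 (1.0 equiv), acetone, reflux, 6 h; excess 1 recovered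
Reagents that add atoms: none
Why: Williamson ether synthesis in which the phenoxide displaces only the allylic bromide (SN2) while the vinylic C–Br stays inert, and the excess of the symmetric diol keeps bis-alkylation low; no stereocentre is formed.

Step 2
Reactants: 3 3-[(2-bromoprop-2-en-1-yl)oxy]-2-methoxyphenol
Product: 5 4-(2-bromoprop-2-en-1-yl)-2-methoxybenzene-1,3-diol, via ortho-dienone 4 (not isolated)
Conditions: PhNEt2, 190 °C, Ar, 3 h
Reagents that add atoms: none
Why: Aromatic Claisen rearrangement ([3,3] shift to the free ortho carbon, then tautomerisation); the minor path through the OMe-bearing ortho carbon and a Cope shift to the para carbon gives the same compound 5, because the two positions are equivalent once both OH groups are free.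

Step 3
Reactants: 5 4-(2-bromoprop-2-en-1-yl)-2-methoxybenzene-1,3-diol; 6 (2,4,5-trimethoxyphenyl)boronic acid
Product: 7 2-methoxy-4-[2-(2,4,5-trimethoxyphenyl)prop-2-en-1-yl]benzene-1,3-diol
Conditions: Pd(dppf)Cl2 (3 mol%), K2CO3 (3 equiv), 1,4-dioxane/H2O 4:1, 80 °C, 4 h; chromatography on Et3N-deactivated silica
Reagents that add atoms: none
Why: Suzuki–Miyaura coupling at the vinylic C–Br, which tolerates free phenols; dppf on palladium does not favour C–O reductive elimination, so closure to a benzofuran is suppressed; no stereocentre is formed.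

Step 4
Reactants: 7 2-methoxy-4-[2-(2,4,5-trimethoxyphenyl)prop-2-en-1-yl]benzene-1,3-diol
Product: 8 (3S)-8-methoxy-3-(2,4,5-trimethoxyphenyl)-3,4-dihydro-2H-chromen-7-ol
Conditions: 3,6-di-tert-butyl-9-mesityl-10-phenylacridinium tetrafluoroborate (2 mol%), 2'-(diphenylphosphoryl)-1,1'-binaphthalene-2-thiol (10 mol%, antipode chosen for the (3S) product), 2,6-lutidine (10 mol%), 1,2-dichloroethane (0.02 M), 450 nm LED, −20 °C, Ar
Reagents that add atoms: none
Why: Proposed new method: the excited acridinium oxidises the trimethoxystyrene unit (the most easily oxidised π-system of 7) to its radical cation, the ortho-phenol adds to the terminal CH2 in a 6-endo, anti-Markovnikov sense to form O1–C2 and a planar tertiary benzylic radical at C3, and this radical takes hydrogen from the S–H of the axially chiral arenethiol, whose bond (about 79 kcal/mol) is weaker than the new C3–H (about 84 kcal/mol) so the transfer is irreversible, and whose P=O group docks the 7-OH by a hydrogen bond so that one face of the radical is presented to sulfur, giving (S); the thiyl radical is then reduced by the acridinyl radical and reprotonated, which closes both cycles, and the lutidine buffer blocks acid-catalysed 5-exo Markovnikov closure; the closest known reaction types are the racemic acridinium/arenethiol anti-Markovnikov hydroetherification of alkenols, its chiral-anion variant (which controls only the carbon that bears oxygen), and peptide-thiol-controlled enantioselective hydrogen atom transfer in radical hydroamination, none of which uses a phenol nucleophile, a chiral arenethiol or a benzylic radical.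

Step 5
Reactants: 8 (3S)-8-methoxy-3-(2,4,5-trimethoxyphenyl)-3,4-dihydro-2H-chromen-7-ol
Product: 11 (3S)-3-(3-hydroxy-2,4,5-trimethoxyphenyl)-8-methoxy-3,4-dihydro-2H-chromen-7-ol, via dilithio species 9 (not isolated), via lithium aryltrimethoxyborate 10 (not isolated)
Conditions: n-BuLi (2.5 equiv), TMEDA (2.5 equiv), THF, −20 to 0 °C, 2 h; B(OMe)3 (3 equiv), −78 °C to rt; AcOH, 30% H2O2, 0 °C to rt
Reagents that add atoms: n-butyllithium, [Li]CCCC (lithium of 9 and 10); trimethyl borate, COB(OC)OC (boron and methoxy groups of 10); hydrogen peroxide, OO (the new oxygen of 11)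
Why: Directed ortho-metalation: after the 7-OH is deprotonated, n-BuLi removes the C3'–H flanked by the 2'- and 4'-methoxy groups, and borate trapping with peroxide-induced aryl migration places OH exactly there; C3 is untouched because its tertiary benzylic C–H on an electron-rich aryl group is far less kinetically acidic and, being axial, is not antiperiplanar to C2–O1.

## Compound list
1 | 2-methoxybenzene-1,3-diol | COc1c(O)cccc1O | starting material
2 | 2,3-dibromoprop-1-ene | C=C(Br)CBr | starting material
3 | 3-[(2-bromoprop-2-en-1-yl)oxy]-2-methoxyphenol | COc1c(O)cccc1OCC(Br)=C | intermediate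
4 | 6-(2-bromoprop-2-en-1-yl)-3-hydroxy-2-methoxycyclohexa-2,4-dien-1-one (racemic, transient) | O=C1C(OC)=C(O)C=CC1CC(Br)=C | intermediate
5 | 4-(2-bromoprop-2-en-1-yl)-2-methoxybenzene-1,3-diol | C=C(Br)Cc1ccc(O)c(OC)c1O | intermediate
6 | (2,4,5-trimethoxyphenyl)boronic acid | COc1cc(OC)c(B(O)O)cc1OC | starting material
7 | 2-methoxy-4-[2-(2,4,5-trimethoxyphenyl)prop-2-en-1-yl]benzene-1,3-diol | C=C(Cc1ccc(O)c(OC)c1O)c1cc(OC)c(OC)cc1OC | intermediate
8 | (3S)-8-methoxy-3-(2,4,5-trimethoxyphenyl)-3,4-dihydro-2H-chromen-7-ol | COc1cc([C@H]2COc3c(ccc(O)c3OC)C2)c(OC)cc1OC | intermediate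
9 | lithium (3S)-3-(3-lithio-2,4,5-trimethoxyphenyl)-8-methoxy-3,4-dihydro-2H-chromen-7-olate | COc1cc([C@H]2COc3c(ccc(O[Li])c3OC)C2)c(OC)c([Li])c1OC | intermediate
10 | dilithium salt of the (3S)-7-oxido-3'-(trimethoxyborate) of 8 | [Li+].[Li+].COc1cc([C@H]2COc3c(ccc([O-])c3OC)C2)c(OC)c([B-](OC)(OC)OC)c1OC | intermediate
11 | (3S)-3-(3-hydroxy-2,4,5-trimethoxyphenyl)-8-methoxy-3,4-dihydro-2H-chromen-7-ol, i.e. (3S)-7,3'-dihydroxy-8,2',4',5'-tetramethoxyisoflavan | COc1cc([C@H]2COc3c(ccc(O)c3OC)C2)c(OC)c(O)c1OC | target

Total step count: 5. Longest linear sequence: 5 (1 → 3 → 5 → 7 → 8 → 11).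

## Steps most likely to fail

**Step 4 (the proposed new step).** The risks are low enantioselectivity, isomerisation of the alkene into conjugation through loss of an allylic proton from the radical cation, acid-catalysed 5-exo closure, and loss of the thiol by thiol-ene addition.

The fallback uses known chemistry, sets out from 7 and comes back at 8. Both phenols of 7 are silylated (TBSCl, imidazole, DMF) to give the bis(tert-butyldimethylsilyl) ether of 7 F1. Asymmetric anti-Markovnikov hydroboration of this 1,1-disubstituted aryl alkene sets the stereocentre and gives the (S)-primary pinacol boronate F2. This step uses the CoCl2 complex of a chiral iminopyridine-oxazoline ligand, NaBHEt3 and HBpin in THF. Oxidation with NaBO3·4H2O gives the (S)-primary alcohol F3. Tetrabutylammonium fluoride frees the phenols to give the (S)-triol F4. An intramolecular Mitsunobu etherification (PPh3, DIAD, THF, high dilution) then closes the same O1–C2 bond without touching C3 and delivers 8.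

**Step 5.** The risks are sluggish or unselective lithiation of the poorly soluble lithium phenoxide, base-induced opening of ring C through loss of the C3–H, and over-oxidation of the electron-rich phenols.

The fallback sets out from 5 and comes back at 11, putting the oxygen on ring B before the coupling.
- Commercial 2,3,6-trimethoxybenzaldehyde (COc1ccc(OC)c(C=O)c1OC) is brominated with NBS in MeCN, meta to the formyl group and para to the 2-methoxy group, to give 3-bromo-2,5,6-trimethoxybenzaldehyde F5.
- Baeyer–Villiger oxidation with mCPBA gives 3-bromo-2,5,6-trimethoxyphenyl formate F6.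
- Methanolysis (K2CO3, MeOH) gives 3-bromo-2,5,6-trimethoxyphenol F7.
- Miyaura borylation (B2pin2, Pd(dppf)Cl2, KOAc, dioxane) gives 2,3,6-trimethoxy-5-(pinacolboryl)phenol F8.
- Suzuki–Miyaura coupling of F8 with 5 under the conditions of step 3 gives 4-[2-(3-hydroxy-2,4,5-trimethoxyphenyl)prop-2-en-1-yl]-2-methoxybenzene-1,3-diol F9.
- Ring closure of F9 under the conditions of step 4 gives 11 directly.

**Step 3.** The risks are closure of the ortho-(2-bromoallyl)phenol to a 2-methylbenzofuran under palladium and base, and protodeboronation of the electron-rich boronic acid.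

The fallback sets out from 6 and 1 and comes back at 7, attaching the aryl group before the rearrangement. Compound 6 is coupled with 2-bromoprop-2-en-1-ol (C=C(Br)CO) using Pd(PPh3)4 and K2CO3 in dioxane/H2O to give 2-(2,4,5-trimethoxyphenyl)prop-2-en-1-ol F10. Mitsunobu etherification with an excess of 1 (PPh3, DIAD, THF) gives 2-methoxy-3-{[2-(2,4,5-trimethoxyphenyl)prop-2-en-1-yl]oxy}phenol F11. Thermal Claisen rearrangement (PhNEt2, 180 °C) through the 6-(2-arylallyl) ortho-dienone F12 gives 7.

## Further compounds
F1 | step 4 | 1,3-bis(tert-butyldimethylsilyloxy)-2-methoxy-4-[2-(2,4,5-trimethoxyphenyl)prop-2-en-1-yl]benzene | C=C(Cc1ccc(O[Si](C)(C)C(C)(C)C)c(OC)c1O[Si](C)(C)C(C)(C)C)c1cc(OC)c(OC)cc1OC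
F2 | step 4 | 2-{(2S)-3-[2,4-bis(tert-butyldimethylsilyloxy)-3-methoxyphenyl]-2-(2,4,5-trimethoxyphenyl)propyl}-4,4,5,5-tetramethyl-1,3,2-dioxaborolane | COc1cc([C@@H](CB2OC(C)(C)C(C)(C)O2)Cc2ccc(O[Si](C)(C)C(C)(C)C)c(OC)c2O[Si](C)(C)C(C)(C)C)c(OC)cc1OC
F3 | step 4 | (2S)-3-[2,4-bis(tert-butyldimethylsilyloxy)-3-methoxyphenyl]-2-(2,4,5-trimethoxyphenyl)propan-1-ol | COc1cc([C@@H](CO)Cc2ccc(O[Si](C)(C)C(C)(C)C)c(OC)c2O[Si](C)(C)C(C)(C)C)c(OC)cc1OC
F4 | step 4 | 4-[(2S)-3-hydroxy-2-(2,4,5-trimethoxyphenyl)propyl]-2-methoxybenzene-1,3-diol | COc1cc([C@@H](CO)Cc2ccc(O)c(OC)c2O)c(OC)cc1OC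
F5 | step 5 | 3-bromo-2,5,6-trimethoxybenzaldehyde | COc1cc(Br)c(OC)c(C=O)c1OC
F6 | step 5 | 3-bromo-2,5,6-trimethoxyphenyl formate | COc1cc(Br)c(OC)c(OC=O)c1OC
F7 | step 5 | 3-bromo-2,5,6-trimethoxyphenol | COc1cc(Br)c(OC)c(O)c1OC
F8 | step 5 | 2,3,6-trimethoxy-5-(4,4,5,5-tetramethyl-1,3,2-dioxaborolan-2-yl)phenol | COc1cc(B2OC(C)(C)C(C)(C)O2)c(OC)c(O)c1OC
F9 | step 5 | 4-[2-(3-hydroxy-2,4,5-trimethoxyphenyl)prop-2-en-1-yl]-2-methoxybenzene-1,3-diol | C=C(Cc1ccc(O)c(OC)c1O)c1cc(OC)c(OC)c(O)c1OC
F10 | step 3 | 2-(2,4,5-trimethoxyphenyl)prop-2-en-1-ol | C=C(CO)c1cc(OC)c(OC)cc1OC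
F11 | step 3 | 2-methoxy-3-{[2-(2,4,5-trimethoxyphenyl)prop-2-en-1-yl]oxy}phenol | C=C(COc1cccc(O)c1OC)c1cc(OC)c(OC)cc1OC
F12 | step 3 | 3-hydroxy-2-methoxy-6-[2-(2,4,5-trimethoxyphenyl)prop-2-en-1-yl]cyclohexa-2,4-dien-1-one (racemic, transient) | O=C1C(OC)=C(O)C=CC1CC(=C)c1cc(OC)c(OC)cc1OC
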